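## Structural features

The target is a flavan: a benzene ring (ring A) fused through C4a and C8a to a dihydropyran ring, with a second benzene ring (ring B) attached at C2. Ring A is substituted everywhere except C6, with methoxy at C5, hydroxyl at C7 and a prenyl (3-methylbut-2-enyl) group at C8, next to the ring oxygen O1. Ring B carries hydroxyl and methoxy groups in a 3,5-relationship. C2 is the only stereocentre and has the R configuration. It stands alone, because C3 and C4 are bare methylene groups that offer no neighbouring stereocentre or functional group to relay chirality. The fragile parts are the prenyl double bond (it adds the adjacent C7 hydroxyl under acid and does not survive ordinary hydrogenation), the two electron-rich phenols and the benzylic C2–O1 bond. The real difficulty is to set an isolated benzylic ether stereocentre by catalyst control while placing three different groups on ring A with full regiocontrol. The key step uses the fact that the chain O1–C2–C3–C4, fused to ring A at C8a and C4a, maps onto a salicylaldehyde (C4 as the formyl carbon on C4a, O1 as the hydroxyl on C8a) joined to the β and α carbons of a cinnamaldehyde (C2 and C3), as long as C3 carries a formyl group for a while.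

## Logic of the disconnections

18 to 17: the two phenolic O–Si bonds are cut. Both phenols are masked in the same way, so one fluoride step ends the synthesis and no acid ever meets the free C7 hydroxyl next to the prenyl group. The forward step must be buffered so that the phenoxides are not left in base.

17 to 16: a formyl carbon is added back at C3 (the C3–CHO bond is the one cut in the forward sense). This restores the activating group that the bare C3–C4 ethylene lacks. The forward step must remove one carbon without eliminating O1 from C2 and without touching the prenyl alkene.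

16 to 14 (through 15): the C3–C4 single bond is traced back to a C3=C4 double bond conjugated with the formyl group. This turns the pyran ring into the direct product of a condensation. The forward step must be a 1,4-reduction that spares the isolated trisubstituted alkene and avoids any enolate or enamine that could expel O1.

14 to 9 and 12 (through 13): O1–C2 and C3–C4 are cut. This divides the molecule into two aromatic aldehydes of similar size and removes the only stereocentre, so chirality comes entirely from a catalyst. The forward step needs a single free phenol (the one ortho to the formyl group) and high enantioface control at C2.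

12 to 11 to 10: the Cα=Cβ bond of the enal is cut (two-carbon olefination of an aryl aldehyde), then the O–Si bond. The forward olefination must stop after one homologation and give the E alkene.

9 to 8 to 7: the O–Si bond at the hydroxyl para to the formyl group is cut, then both acetal C–O bonds. The forward silylation relies on the hydrogen bond that ties up the ortho hydroxyl. The acid step must not add a hydroxyl to the prenyl group.

7 to 5 (through 6): the aryl–CHO bond is cut. Because 5 is symmetric, only one kind of ring hydrogen is left, so the regiochemistry is fixed by the substrate. The forward metalation must take place on the ring and not at the benzylic, allylic CH2 of the prenyl group.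

5 to 2 and 3 (through 4): the aryl–CH2 bond is cut. This gives a commercial allylic bromide and a symmetric arene. The forward metalation must occur between the two acetal oxygens, and the coupling must be SN2 and not SN2′.

2 to 1: the two O–CH2OMe bonds are cut, leading to a commercial phenol. The acetals are needed as directing groups for the two metalations.

## Other disconnections considered

Alternative 1: The cut runs through ring A itself (C7–C8, C4a–C8a, C6–C7). It leads to cyclobutenone A2, in which the stereocentre, both pyran methylenes and an alkynyl ether oxygen (the future O1) already sit in a tether.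
- Forward key step: heating A2 would open the four-membered ring to a vinylketene, which would add across the tethered ynol ether in a [2+2] sense. A 4π opening, a 6π closure and tautomerisation would then give A1, with ring A and the pyran ring formed together.
- In its favour: the positions of methoxy, hydroxyl and prenyl follow from connectivity alone. The C7 phenol emerges free and already distinguished from the ring B phenol. No carbon has to be excised, and the stereocentre would come from a dependable aryl ketone reduction well before the key step.
- Against it here: A2 is a secondary benzylic alkynyl ether with β-hydrogens. This class tends to lose ketene by retro-ene fragmentation or to rearrange sigmatropically at benzannulation temperatures. The [2+2] event must also occur inside a tether that closes a six-membered ring.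
- Comparison: on regiocontrol of ring A and on freedom from sacrificial atoms this alternative is the better plan, and on the final deprotection (one fluoride step) it is the equal. Mechanistically it is a thermal pericyclic cascade with less close analogy for this substitution pattern than the amine-catalysed annulation has for salicylaldehydes. Making A2 (chiral alcohol, alkynyl ether, prenylated acetylide, 2-alkyl-3-methoxycyclobutenone) would take clearly more steps than the longest line of the chosen route.

Alternative 2: The cut is at C2–C3 and O1–C8a of a pyranone, and ring A is left for later.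
- Forward key step: aldehyde 11 and siloxy diene A4 would combine in a hetero-Diels–Alder reaction under a chiral titanium catalyst (Ti(OiPr)4 with an axially chiral binaphthol ligand). Acid work-up would eliminate methanol and give pyranone A3.
- In its favour: this is one of the most dependable enantioselective reactions of aromatic aldehydes. C2 is set in the first C–C bond-forming step, and A3 is one step from 11. On reliability and earliness of enantiocontrol it is better than the chosen plan.
- Against it here: A3 has neither ring A nor the right oxidation level. The C4a=C8a enol ether bond would have to be built into a benzene ring carrying methoxy at C5, hydroxyl at C7 and prenyl at C8, and the C4 carbonyl would have to be removed. C2 of A3 is β to the ketone, so the enolate chemistry needed for the annulation invites loss of O1 and racemisation.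
- Comparison: both plans use one catalytic asymmetric step on a ring B electrophile. The chosen plan pays with two steps for a sacrificial carbon; the alternative pays with a deoxygenation and an arene construction. It is more linear and clearly longer.

Alternative 3: The cut is at C4–C4a and C8a–O1.
- Forward key step: aryl iodide A6 and enantiopure oxetane A7 would be joined by Pd(OAc)2 with norbornene A8. The sequence is oxidative addition of A6, insertion of A8, C–H palladation at C4a, opening of A7 at its CH2 carbon (C4–C4a), extrusion of A8 and C–O reductive elimination at C8a, giving A5.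
- In its favour: it is the most convergent option. It needs no sacrificial carbon and no redox adjustment after ring closure, only desilylation. The stereocentre arrives with A7 and is not a reacting centre. The ortho prenyl group of A6 supplies the ortho substituent that this relay chemistry needs for clean mono-functionalisation.
- Against it here: A6 bears iodine meta to both oxygen substituents, where neither electrophilic iodination nor directed metalation places it, so its regiocontrolled synthesis would be long. A7 needs its own asymmetric synthesis. In the key step the C4a hydrogen is flanked by a methoxy group, the prenyl alkene can insert into or be isomerised by aryl-palladium species, and opening of A7 at its benzylic carbon would leak regio- and stereochemistry.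
- Comparison: on steps after the key step (one against three) and on stereochemical security it is better than the chosen plan. On precursor access and on predictability of the key step for this substrate it is weaker.

Key step: step 8

## Remarks and assumptions

- Compounds 9, 12 and 14 were checked atom by atom against 18 and need no correction. The spatial arrangement at C2 is the same from 13 to 18. Only the CIP letter changes: S in 14 and 15, where C3 outranks the aryl group, and R in 13 and 16–18.
- The sense of induction in step 8 is assigned with the usual shielding model for iminium ions of 2-(diarylsilyloxymethyl)pyrrolidines (E, s-trans iminium, attack anti to the bulky group). On that model the (R)-catalyst gives (2S)-14. If the opposite sense were found, the (S)-catalyst would be used.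
- The formyl group of ring A is introduced by directed metalation while the acetals are still in place, so acid meets the prenyl group only once, on a ring deactivated by the aldehyde.
- The conjugate reduction is done by hydrosilylation so that no enamine or enolate with a β-aryloxy leaving group is formed.

## Route

Step 1
Reactants: 1 5-methoxyresorcinol (5-methoxybenzene-1,3-diol)
Product: 2 1-methoxy-3,5-bis(methoxymethoxy)benzene
Conditions: NaH (2.4 equiv), MOMCl (2.4 equiv), DMF, 0 °C to rt
Reagents that add atoms: chloromethyl methyl ether (MOMCl), COCCl
Why: O-alkylation of both phenoxides (Williamson type); the two acetal ethers are chosen because they are strong ortho-directing groups for the two metalations that follow.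

Step 2
Reactants: 2 1-methoxy-3,5-bis(methoxymethoxy)benzene; 3 prenyl bromide (1-bromo-3-methylbut-2-ene)
Product: 5 5-methoxy-1,3-bis(methoxymethoxy)-2-(3-methylbut-2-en-1-yl)benzene, via aryllithium 4 (not isolated)
Conditions: n-BuLi (1.1 equiv), THF, 0 °C; then CuI (10 mol %), 3 (1.3 equiv), −78 °C to rt
Reagents that add atoms: none
Why: Directed ortho-metalation; the hydrogen between the two methoxymethoxy groups is held by two chelating acetal oxygens, so 4 should form there, and copper-catalysed SN2 coupling with the primary allylic bromide 3 should give 5, whose symmetry makes the two remaining ring hydrogens equivalent.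

Step 3
Reactants: 5 5-methoxy-1,3-bis(methoxymethoxy)-2-(3-methylbut-2-en-1-yl)benzene
Product: 7 6-methoxy-2,4-bis(methoxymethoxy)-3-(3-methylbut-2-en-1-yl)benzaldehyde, via aryllithium 6 (not isolated)
Conditions: n-BuLi (1.2 equiv), THF, −20 to 0 °C; then DMF (3 equiv), −78 °C to rt; H2O
Reagents that add atoms: N,N-dimethylformamide (DMF), CN(C)C=O
Why: A second directed ortho-metalation at the only kind of ring hydrogen left (flanked by a methoxymethoxy and a methoxy group), followed by formylation of 6 with DMF. This avoids electrophilic formylation of a free prenylated resorcinol and places the prenyl group at the future C8 without ambiguity.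

Step 4
Reactants: 7 6-methoxy-2,4-bis(methoxymethoxy)-3-(3-methylbut-2-en-1-yl)benzaldehyde
Product: 8 2,4-dihydroxy-6-methoxy-3-(3-methylbut-2-en-1-yl)benzaldehyde
Conditions: 3 M HCl (aq), MeOH, rt
Reagents that add atoms: none
Why: Acid-catalysed acetal exchange with methanol cleaves both aryl methoxymethyl ethers. The formyl group lowers the nucleophilicity of the ring and of the phenols, which should hold back addition of a hydroxyl to the prenyl double bond at room temperature.

Step 5
Reactants: 8 2,4-dihydroxy-6-methoxy-3-(3-methylbut-2-en-1-yl)benzaldehyde
Product: 9 4-[(tert-butyldimethylsilyl)oxy]-2-hydroxy-6-methoxy-3-(3-methylbut-2-en-1-yl)benzaldehyde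
Conditions: TBSCl (1.05 equiv), imidazole (2.2 equiv), CH2Cl2, 0 °C
Reagents that add atoms: tert-butyldimethylsilyl chloride (TBSCl), CC(C)(C)[Si](C)(C)Cl
Why: Chemoselective silylation; the C2 hydroxyl is locked in a hydrogen bond to the formyl group and flanked on both sides, so the more acidic and more accessible C4 hydroxyl should react first with one equivalent of chlorosilane.

Step 6
Reactants: 10 3-hydroxy-5-methoxybenzaldehyde
Product: 11 3-[(tert-butyldimethylsilyl)oxy]-5-methoxybenzaldehyde
Conditions: TBSCl (1.2 equiv), imidazole (2.5 equiv), DMF, rt
Reagents that add atoms: tert-butyldimethylsilyl chloride (TBSCl), CC(C)(C)[Si](C)(C)Cl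
Why: Standard silylation of a phenol; it masks the ring B hydroxyl so that only one free phenol is present in step 8.

Step 7
Reactants: 11 3-[(tert-butyldimethylsilyl)oxy]-5-methoxybenzaldehyde
Product: 12 (2E)-3-{3-[(tert-butyldimethylsilyl)oxy]-5-methoxyphenyl}prop-2-enal
Conditions: Ph3P=CHCHO (1.2 equiv), toluene, 80 °C
Reagents that add atoms: (triphenylphosphoranylidene)acetaldehyde, O=CC=P(c1ccccc1)(c1ccccc1)c1ccccc1
Why: Wittig olefination with a stabilised formyl ylide should give the E enal under neutral conditions that the aryl silyl ether tolerates. A small excess of ylide and moderate temperature limit a second homologation.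

Step 8
Reactants: 9 4-[(tert-butyldimethylsilyl)oxy]-2-hydroxy-6-methoxy-3-(3-methylbut-2-en-1-yl)benzaldehyde; 12 (2E)-3-{3-[(tert-butyldimethylsilyl)oxy]-5-methoxyphenyl}prop-2-enal
Product: 14 (2S)-7-[(tert-butyldimethylsilyl)oxy]-2-{3-[(tert-butyldimethylsilyl)oxy]-5-methoxyphenyl}-5-methoxy-8-(3-methylbut-2-en-1-yl)-2H-chromene-3-carbaldehyde, via aldol adduct 13 (not isolated)
Conditions: 12 (1.5 equiv), (R)-2-[diphenyl(trimethylsilyloxy)methyl]pyrrolidine (20 mol %), 2-nitrobenzoic acid (20 mol %), 4 Å MS, toluene, rt
Reagents that add atoms: none
Why: Condensation of 12 with the secondary amine gives an E, s-trans iminium ion whose β-carbon (the future C2) is attacked by the C8a hydroxyl of 9, forming O1–C2 (oxa-Michael addition). The resulting enamine adds to the neighbouring formyl group (intramolecular aldol, C3–C4) to give 13, largely in catalyst-bound form, and dehydration with hydrolysis releases the catalyst and the conjugated enal 14. The closest known reaction type is the amine-catalysed asymmetric oxa-Michael/aldol condensation of salicylaldehydes with cinnamaldehydes to 2-aryl-2H-chromene-3-carbaldehydes. The pyran ring is closed in the aldol event, a 6-exo-trig (enolexo) attack of the enamine carbon on the aldehyde carbon. C2 is controlled by the diphenyl(trimethylsilyloxy)methyl group, which blocks one face of the iminium ion so that oxygen adds from the open face; on this model the (R)-catalyst leads to (2S)-14. The step needs enantioface selectivity and reaction at a single phenol; the latter is secured because O7 and the ring B oxygen are silylated and the only free hydroxyl sits ortho to the formyl group. The acid co-catalyst and the sieves should speed aldol closure and dehydration, so that the reversible oxa-Michael addition does not erode the selectivity.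

Step 9
Reactants: 14 (2S)-7-[(tert-butyldimethylsilyl)oxy]-2-{3-[(tert-butyldimethylsilyl)oxy]-5-methoxyphenyl}-5-methoxy-8-(3-methylbut-2-en-1-yl)-2H-chromene-3-carbaldehyde
Product: 16 (2R)-7-[(tert-butyldimethylsilyl)oxy]-2-{3-[(tert-butyldimethylsilyl)oxy]-5-methoxyphenyl}-5-methoxy-8-(3-methylbut-2-en-1-yl)chromane-3-carbaldehyde (mixture of C3 epimers), via silyl enol ether 15 (not isolated)
Conditions: Et3SiH (1.5 equiv), RhCl(PPh3)3 (2 mol %), toluene, 50 °C; then 1 M HCl (aq), THF, 0 °C
Reagents that add atoms: none
Why: Rhodium-catalysed 1,4-hydrosilylation of an enal with a monohydrosilane delivers hydride to C4 and silicon to oxygen, giving 15 without touching the isolated trisubstituted prenyl alkene; mild acid hydrolysis then protonates C3. No enolate or enamine is formed, so O1 should not be expelled from C2 and the stereocentre is kept; the C3 epimer mixture is irrelevant.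

Step 10
Reactants: 16 (2R)-7-[(tert-butyldimethylsilyl)oxy]-2-{3-[(tert-butyldimethylsilyl)oxy]-5-methoxyphenyl}-5-methoxy-8-(3-methylbut-2-en-1-yl)chromane-3-carbaldehyde
Product: 17 (2R)-7-[(tert-butyldimethylsilyl)oxy]-2-{3-[(tert-butyldimethylsilyl)oxy]-5-methoxyphenyl}-5-methoxy-8-(3-methylbut-2-en-1-yl)chromane
Conditions: RhCl(PPh3)3 (1.1 equiv), toluene (degassed), 110 °C
Reagents that add atoms: none
Why: Tsuji–Wilkinson decarbonylation; oxidative addition of the formyl C–H bond to rhodium, extrusion of CO and C–H reductive elimination replace the formyl group by hydrogen, and the complex ends as RhCl(CO)(PPh3)2. C3 becomes a methylene group and C2 is not involved.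

Step 11
Reactants: 17 (2R)-7-[(tert-butyldimethylsilyl)oxy]-2-{3-[(tert-butyldimethylsilyl)oxy]-5-methoxyphenyl}-5-methoxy-8-(3-methylbut-2-en-1-yl)chromane
Product: 18 (2R)-2-(3-hydroxy-5-methoxyphenyl)-5-methoxy-8-(3-methylbut-2-en-1-yl)chroman-7-ol (CNP0389420.1)
Conditions: TBAF (2.5 equiv), AcOH (2.5 equiv), THF, 0 °C to rt
Reagents that add atoms: none
Why: Fluoride cleaves both aryl silyl ethers; acetic acid buffers the phenoxides, and no acid strong enough to cyclise the C7 hydroxyl onto the prenyl group is present.

## Compound list

1 | 5-methoxyresorcinol | COc1cc(O)cc(O)c1 | starting material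
2 | 1-methoxy-3,5-bis(methoxymethoxy)benzene | COCOc1cc(OC)cc(OCOC)c1 | intermediate
3 | prenyl bromide | CC(C)=CCBr | starting material
4 | [4-methoxy-2,6-bis(methoxymethoxy)phenyl]lithium | [Li]c1c(OCOC)cc(OC)cc1OCOC | intermediate (not isolated)
5 | 5-methoxy-1,3-bis(methoxymethoxy)-2-(3-methylbut-2-en-1-yl)benzene | COCOc1cc(OC)cc(OCOC)c1CC=C(C)C | intermediate
6 | [6-methoxy-2,4-bis(methoxymethoxy)-3-(3-methylbut-2-en-1-yl)phenyl]lithium | [Li]c1c(OC)cc(OCOC)c(CC=C(C)C)c1OCOC | intermediate (not isolated)
7 | 6-methoxy-2,4-bis(methoxymethoxy)-3-(3-methylbut-2-en-1-yl)benzaldehyde | COCOc1cc(OC)c(C=O)c(OCOC)c1CC=C(C)C | intermediate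
8 | 2,4-dihydroxy-6-methoxy-3-(3-methylbut-2-en-1-yl)benzaldehyde | COc1cc(O)c(CC=C(C)C)c(O)c1C=O | intermediate
9 | 4-[(tert-butyldimethylsilyl)oxy]-2-hydroxy-6-methoxy-3-(3-methylbut-2-en-1-yl)benzaldehyde | O=Cc1c(O)c(CC=C(C)C)c(O[Si](C)(C)C(C)(C)C)cc1OC | intermediate
10 | 3-hydroxy-5-methoxybenzaldehyde | COc1cc(O)cc(C=O)c1 | starting material
11 | 3-[(tert-butyldimethylsilyl)oxy]-5-methoxybenzaldehyde | COc1cc(O[Si](C)(C)C(C)(C)C)cc(C=O)c1 | intermediate
12 | (2E)-3-{3-[(tert-butyldimethylsilyl)oxy]-5-methoxyphenyl}prop-2-enal | COc1cc(O[Si](C)(C)C(C)(C)C)cc(/C=C/C=O)c1 | intermediate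
13 | (2R)-7-[(tert-butyldimethylsilyl)oxy]-2-{3-[(tert-butyldimethylsilyl)oxy]-5-methoxyphenyl}-4-hydroxy-5-methoxy-8-(3-methylbut-2-en-1-yl)chromane-3-carbaldehyde (C3 and C4 not defined) | COc1cc(O[Si](C)(C)C(C)(C)C)cc([C@H]2C(C=O)C(O)c3c(OC)cc(O[Si](C)(C)C(C)(C)C)c(CC=C(C)C)c3O2)c1 | intermediate (not isolated)
14 | (2S)-7-[(tert-butyldimethylsilyl)oxy]-2-{3-[(tert-butyldimethylsilyl)oxy]-5-methoxyphenyl}-5-methoxy-8-(3-methylbut-2-en-1-yl)-2H-chromene-3-carbaldehyde | COc1cc(O[Si](C)(C)C(C)(C)C)cc([C@H]2C(C=O)=Cc3c(OC)cc(O[Si](C)(C)C(C)(C)C)c(CC=C(C)C)c3O2)c1 | intermediate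
15 | (2S)-7-[(tert-butyldimethylsilyl)oxy]-2-{3-[(tert-butyldimethylsilyl)oxy]-5-methoxyphenyl}-5-methoxy-8-(3-methylbut-2-en-1-yl)-3-[(triethylsilyloxy)methylidene]chromane (enol ether geometry not defined) | COc1cc(O[Si](C)(C)C(C)(C)C)cc([C@H]2C(=CO[Si](CC)(CC)CC)Cc3c(OC)cc(O[Si](C)(C)C(C)(C)C)c(CC=C(C)C)c3O2)c1 | intermediate (not isolated)
16 | (2R)-7-[(tert-butyldimethylsilyl)oxy]-2-{3-[(tert-butyldimethylsilyl)oxy]-5-methoxyphenyl}-5-methoxy-8-(3-methylbut-2-en-1-yl)chromane-3-carbaldehyde (C3 epimers) | COc1cc(O[Si](C)(C)C(C)(C)C)cc([C@H]2C(C=O)Cc3c(OC)cc(O[Si](C)(C)C(C)(C)C)c(CC=C(C)C)c3O2)c1 | intermediate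
17 | (2R)-7-[(tert-butyldimethylsilyl)oxy]-2-{3-[(tert-butyldimethylsilyl)oxy]-5-methoxyphenyl}-5-methoxy-8-(3-methylbut-2-en-1-yl)chromane | COc1cc(O[Si](C)(C)C(C)(C)C)cc([C@H]2CCc3c(OC)cc(O[Si](C)(C)C(C)(C)C)c(CC=C(C)C)c3O2)c1 | intermediate
18 | (2R)-2-(3-hydroxy-5-methoxyphenyl)-5-methoxy-8-(3-methylbut-2-en-1-yl)chroman-7-ol | COc1cc(O)cc([C@H]2CCc3c(OC)cc(O)c(CC=C(C)C)c3O2)c1 | target

## Step count and least certain steps

Total: 11 steps. Longest linear sequence: 9 steps (steps 1–5 and 8–11). Steps 6 and 7 form the short branch to 12.

**Step 8 (key step).** The aldol closure may be slow on an aldehyde that is electron-rich and substituted at both ortho positions, and the reacting phenol is flanked by the prenyl group. The reversible oxa-Michael adduct would then equilibrate, which means incomplete conversion or erosion of enantioselectivity. Fallback: setting out from 9 and 12, catalyst control is given up and the stereocentre is secured by resolution. The annulation is run with achiral pyrrolidine and benzoic acid to give the racemic chromene-3-carbaldehyde F1, and its enantiomers are separated by preparative chromatography on a chiral stationary phase. The (2S) enantiomer is 14, where the route is rejoined. Half of the material is lost this way.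

**Step 10.** Decarbonylation of an α-branched aldehyde is slow. At the temperature needed, the alkylrhodium intermediate may undergo β-hydride elimination or loss of the β-aryloxy group (ring opening), and rhodium hydrides may isomerise the prenyl double bond. Fallback: setting out from 16, the aldehyde is oxidised (NaClO2, NaH2PO4, 2-methylbut-2-ene) to the chromane-3-carboxylic acid F2. This is condensed with N-hydroxypyridine-2-thione and a carbodiimide to the thiohydroxamate ester F3, which is irradiated with tert-butyl thiol (Barton reductive decarboxylation). The C3 radical is quenched by hydrogen transfer, and the route is rejoined at 17.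

**Step 9.** Competing 1,2-hydrosilylation of the formyl group, slow hydride delivery to a trisubstituted electron-rich enal, or loss of O1 by β-elimination during hydrolysis of 15 would lower the return or open the ring. Fallback: setting out from 14, the order is reversed. The enal is decarbonylated first with RhCl(PPh3)3 to the (2R)-2-aryl-2H-chromene F4. Its cis-disubstituted styrene-type C3=C4 bond is then reduced with diimide (2-nitrobenzenesulfonyl hydrazide, Et3N), which discriminates strongly against the trisubstituted prenyl alkene. The route is rejoined at 17. The hazard of this variant is thermal electrocyclic ring opening of F4, which would racemise C2.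

**Step 3.** n-BuLi may remove a proton from the benzylic, allylic CH2 of the prenyl group (lateral metalation) in competition with ring metalation. Fallback: setting out from 5, the acetals are removed first (HCl, MeOH) to give 5-methoxy-2-(3-methylbut-2-en-1-yl)benzene-1,3-diol F5. This is formylated by a Vilsmeier–Haack reaction (POCl3, DMF, MeCN, 0 °C, then aqueous hydrolysis). Because F5 is symmetric, only one isomer can form, and the route is rejoined at 8. The price is acid treatment and electrophilic substitution on a free prenylated resorcinol.

**Step 2.** Metalation may occur partly between the methoxymethoxy and methoxy groups, and the allylic bromide may react in the SN2′ sense; both would give isomeric arenes. Fallback: setting out from 3 and leaving 2 aside, the prenyl group is placed by rearrangement instead of metalation.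
- Commercial 2,4,6-trihydroxybenzaldehyde F6 is converted with two equivalents of MOMCl and iPr2NEt into 2-hydroxy-4,6-bis(methoxymethoxy)benzaldehyde F7.
- O-Alkylation with 3 and K2CO3 gives 2,4-bis(methoxymethoxy)-6-[(3-methylbut-2-en-1-yl)oxy]benzaldehyde F8.
- Heating in N,N-diethylaniline moves the prenyl group to the para position by a Claisen/Cope sequence, giving 6-hydroxy-2,4-bis(methoxymethoxy)-3-(3-methylbut-2-en-1-yl)benzaldehyde F9.
- Methylation (MeI, K2CO3) rejoins the route at 7.

## Further compounds

F1 | step 8 | racemic 7-[(tert-butyldimethylsilyl)oxy]-2-{3-[(tert-butyldimethylsilyl)oxy]-5-methoxyphenyl}-5-methoxy-8-(3-methylbut-2-en-1-yl)-2H-chromene-3-carbaldehyde | COc1cc(O[Si](C)(C)C(C)(C)C)cc(C2C(C=O)=Cc3c(OC)cc(O[Si](C)(C)C(C)(C)C)c(CC=C(C)C)c3O2)c1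
F2 | step 10 | (2R)-7-[(tert-butyldimethylsilyl)oxy]-2-{3-[(tert-butyldimethylsilyl)oxy]-5-methoxyphenyl}-5-methoxy-8-(3-methylbut-2-en-1-yl)chromane-3-carboxylic acid (C3 epimers) | COc1cc(O[Si](C)(C)C(C)(C)C)cc([C@H]2C(C(=O)O)Cc3c(OC)cc(O[Si](C)(C)C(C)(C)C)c(CC=C(C)C)c3O2)c1
F3 | step 10 | 2-thioxopyridin-1(2H)-yl ester of F2 | COc1cc(O[Si](C)(C)C(C)(C)C)cc([C@H]2C(C(=O)On4ccccc4=S)Cc3c(OC)cc(O[Si](C)(C)C(C)(C)C)c(CC=C(C)C)c3O2)c1
F4 | step 9 | (2R)-7-[(tert-butyldimethylsilyl)oxy]-2-{3-[(tert-butyldimethylsilyl)oxy]-5-methoxyphenyl}-5-methoxy-8-(3-methylbut-2-en-1-yl)-2H-chromene | COc1cc(O[Si](C)(C)C(C)(C)C)cc([C@H]2C=Cc3c(OC)cc(O[Si](C)(C)C(C)(C)C)c(CC=C(C)C)c3O2)c1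
F5 | step 3 | 5-methoxy-2-(3-methylbut-2-en-1-yl)benzene-1,3-diol | COc1cc(O)c(CC=C(C)C)c(O)c1
F6 | step 2 | 2,4,6-trihydroxybenzaldehyde | O=Cc1c(O)cc(O)cc1O
F7 | step 2 | 2-hydroxy-4,6-bis(methoxymethoxy)benzaldehyde | COCOc1cc(O)c(C=O)c(OCOC)c1
F8 | step 2 | 2,4-bis(methoxymethoxy)-6-[(3-methylbut-2-en-1-yl)oxy]benzaldehyde | COCOc1cc(OCC=C(C)C)c(C=O)c(OCOC)c1
F9 | step 2 | 6-hydroxy-2,4-bis(methoxymethoxy)-3-(3-methylbut-2-en-1-yl)benzaldehyde | COCOc1cc(O)c(C=O)c(OCOC)c1CC=C(C)C
A1 | alternative 1 | (2R)-2-{3-[(tert-butyldimethylsilyl)oxy]-5-methoxyphenyl}-5-methoxy-8-(3-methylbut-2-en-1-yl)chroman-7-ol | COc1cc(O[Si](C)(C)C(C)(C)C)cc([C@H]2CCc3c(OC)cc(O)c(CC=C(C)C)c3O2)c1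
A2 | alternative 1 | 2-[(3R)-3-{3-[(tert-butyldimethylsilyl)oxy]-5-methoxyphenyl}-3-[(5-methylhex-4-en-1-yn-1-yl)oxy]propyl]-3-methoxycyclobut-2-en-1-one | COc1cc(O[Si](C)(C)C(C)(C)C)cc([C@@H](CCC2=C(OC)CC2=O)OC#CCC=C(C)C)c1
A3 | alternative 2 | (2R)-2-{3-[(tert-butyldimethylsilyl)oxy]-5-methoxyphenyl}-2,3-dihydro-4H-pyran-4-one | COc1cc(O[Si](C)(C)C(C)(C)C)cc([C@H]2CC(=O)C=CO2)c1
A4 | alternative 2 | (E)-1-methoxy-3-(trimethylsilyloxy)buta-1,3-diene | CO/C=C/C(=C)O[Si](C)(C)C
A5 | alternative 3 | (2R)-5-methoxy-2-{3-methoxy-5-[(triisopropylsilyl)oxy]phenyl}-8-(3-methylbut-2-en-1-yl)-7-[(triisopropylsilyl)oxy]chromane | COc1cc(O[Si](C(C)C)(C(C)C)C(C)C)cc([C@H]2CCc3c(OC)cc(O[Si](C(C)C)(C(C)C)C(C)C)c(CC=C(C)C)c3O2)c1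
A6 | alternative 3 | 1-iodo-5-methoxy-2-(3-methylbut-2-en-1-yl)-3-[(triisopropylsilyl)oxy]benzene | COc1cc(I)c(CC=C(C)C)c(O[Si](C(C)C)(C(C)C)C(C)C)c1
A7 | alternative 3 | (2R)-2-{3-methoxy-5-[(triisopropylsilyl)oxy]phenyl}oxetane | COc1cc(O[Si](C(C)C)(C(C)C)C(C)C)cc([C@H]2CCO2)c1
A8 | alternative 3 | norbornene (bicyclo[2.2.1]hept-2-ene) | C1=CC2CCC1C2
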